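(The numbers in the tables stem from a simulated flask from invented constants.)

If a flask is read at one moment and I have to say whether starting material or product leads, I want one time: the moment the two are equal.

all flasks: starting material 0.050 M; gas phase 6.9 mM (held); catalyst 0.10 mM; added ligand 0.32 mM
- maple: protic impurity 0.070 M; run made earlier
- ash: protic impurity 0.11 M; run made earlier
- north: protic impurity 0.0500 M; time 10 h
- east: protic impurity 0.0500 M; time 15 h

| run | time / h | product / % | starting material / % |
|---|---|---|---|
| maple | 1.00 | 4 | 96 |
| maple | 3.00 | 13 | 85 |
| maple | 5.00 | 23 | 75 |
| maple | 8.00 | 34 | 68 |
| ash | 1.00 | 5 | 97 |
| ash | 3.00 | 12 | 87 |
| ash | 5.00 | 20 | 78 |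
| ash | 8.00 | 32 | 68 |

(scatter of a reading: 1.5 percentage points)

- at the start none of the gas phase is in solution
- a reading or a percentage of product counts all its forms, free or not

* which of these there is most of at the end, counted by the starting material in it, north (product / starting material)
* which of these there is most of at the end, counted by the starting material in it, east (product / starting material)
* final amount of the leader among these, as a percentage of the starting material charged, in north
* final amount of the leader among these, as a percentage of the starting material charged, in east

In maple at 8.00 h the two columns add up to 102% of the charge, so I treat product and starting material as sharing the charge, and they are equal when half has reacted. Maple and ash differ by 2 percentage points in product at that time, against a scatter of 1.5 points, although ash holds more protic impurity. I therefore carry maple's last reading over to north and east.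

The early readings show no clear bend, so I solve two extreme flasks through that one reading. In the first, the rate stays constant (zero order): the fraction reacted grows on a straight line and reaches half at 11.8 h. In the second, the rate falls in step with the starting material left (pseudo-first-order): equal times halve what is left, and half has gone at 13.3 h. This second figure is the crossing time, the time at which half the charge has reacted, and it is what I carry forward. If, beyond that reading, the rate does not rise and falls no faster than the starting material, I expect north and east, which differ only in their stopping time, to cross between these two times.

North stops at 10 h, before both, so I expect starting material to lead, at 57.6% to 59.4%. East stops at 15 h, after both, so I expect product to lead, at 54.2% to 63.6%.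

The forecast names starting material at 58% for north and product at 58% for east, noting that “the data cannot distinguish zero-order behaviour (gas- or catalyst-limited) from first-order behaviour”.

The flask gives starting material at 59.0% in north and product at 54.9% in east.

    crystals ⇌ product, rate k1*(cs1 - [product]) while solid is left; crystals form when [product] > cs1 (solubility = 4.40 mM, k = 3.98 × 10⁻⁴ s⁻¹)
    gas phase ⇌ dissolved gas, rate k2*(csat - [dissolved gas]) (kL = 3.00 × 10⁻⁴ s⁻¹)
    catalyst + added ligand ⇌ idle complex (K = 5300 L mol⁻¹, k = 0.249 L mol⁻¹ s⁻¹)
    starting material + dissolved gas + catalyst → catalyst + product (k = 72.3 L² mol⁻² s⁻¹)
    dissolved gas + protic impurity → quenched reagent (k = 9.82 × 10⁻⁴ L mol⁻¹ s⁻¹)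

With the charges of north and east the two are equal at 13.1 h, which is later than the straight-line time and 0.200 h earlier than my crossing time. A neighbouring flask is charged as east but stopped at 6.0 h, before both times. So the same reckoning puts starting material ahead, and halving once per crossing time leaves 73.1% of the charge. In that flask the leader is starting material, at 72.6%.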